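- The amber run (0.54 mol% of free catalyst) ends with a leftover: over its last two readings, free starting material stands at 31.3% of the charge and target at 56.8%, which leaves a gap of 11.9%.

in all of them: starting material 0.23 M

| run | second substrate | partner | free catalyst | remark | time |
|---|---|---|---|---|---|
| amber | 2 equiv | 1.2 equiv | 0.54 mol% | run made earlier |  |
| red | 2 equiv | 1.2 equiv | 1.6 mol% | run made earlier |  |
| north-east | 2.00 equiv | 1.20 equiv | 0.5 mol% |  | 3.0 h |
| south-west | 2.00 equiv | 1.20 equiv | 1 mol% |  | 3.0 h |
| north | 2.00 equiv | 1.20 equiv | 2 mol% |  | 3.0 h |

| run | time / min | target / % | starting material / % | catalyst intermediate A / % |
|---|---|---|---|---|
| amber | 30.0 | 48.5 | 35.7 | 0.1 |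
| amber | 60.0 | 55.1 | 32.0 | 0 |
| amber | 90.0 | 57.0 | 31.4 | 0.1 |
| amber | 120 | 56.5 | 31.3 | 0 |
| red | 15.0 | 54.9 | 32.4 | 0 |
| red | 40.0 | 58.5 | 29.9 | 0.4 |
| red | 80.0 | 58.8 | 29.5 | 0.3 |
| red | 120 | 58.7 | 30.0 | 0.3 |

(readings scatter by 0.3 percentage points)

- what was read earlier has a scatter of 0.3 percentage points, one standard deviation
- steps thought possible: second substrate + free catalyst <-> catalyst intermediate B; starting material + free catalyst <-> catalyst intermediate A; partner + catalyst intermediate A -> free catalyst + target; partner + catalyst intermediate B -> free catalyst + second product; starting material <-> dormant form
- a reading of starting material is of its free form alone

* which of these there is most of at the end, counted by the starting material in it, north-east (target / starting material / catalyst intermediate A)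
* which of these there is most of at the end, counted by the starting material in it, south-west (target / starting material / catalyst intermediate A)
* which of these there is most of at the end, counted by the starting material in it, north (target / starting material / catalyst intermediate A)
* amount of the one of these that there is most of at the end, in percent of the starting material charged, north-east
* amount of the one of these that there is most of at the end, in percent of the starting material charged, south-west
* amount of the one of these that there is most of at the end, in percent of the starting material charged, north

- I write the balance of the starting material. Catalyst intermediate A reads 0.1% at that stage, far less than the gap, so I book the gap as dormant form, which a reading of starting material does not count.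
- I read the step to the dormant form as a reversible first-order exchange, so on a plateau I take the dormant form as proportional to free starting material, like a tank that follows its neighbour's level. In the amber run, the part of the charge not turned into target, divided by free starting material, reads 1.38. I call this plateau ratio the hold-back factor, and on a plateau I reckon target as the whole charge less this factor times free starting material.
- The red run (1.6 mol%) gives two separate routes to its target. Its last three target readings average 58.7%. Its own free starting material, 29.8%, with the factor from the amber run gives 58.9%. They part by 0.20 percentage points, less than the scatter of one reading, so I trust the factor.
- For the north flask (2 mol%) I extend both routes on the logarithm of the loading. Target read directly gives 59.1%. Free starting material extended to 29.5% and passed through the factor gives 59.3%. These two part by 0.20 points, again within the scatter.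
- The amber run is flat from 90.0 min, earlier than the time asked, so I treat the new flasks as plateaus. The factor route then gives me 56.6% target for north-east and 58.0% for south-west, alongside 59.3% for north.
- The forecast, “Interpolating on log loading”, names target as the largest pool in each flask. It gives 56.7% (55.9% to 57.4%) for north-east, 57.9% (57.2% to 58.6%) for south-west and 59% (58.3% to 60%) for north. My north figure differs from its central value but lies inside its range.

    second substrate + free catalyst ⇌ catalyst intermediate B (K = 5.10 /M, k = 2.70 /M/s)
    starting material + free catalyst ⇌ catalyst intermediate A (K = 2.50 /M, k = 19.0 /M/s)
    partner + catalyst intermediate A → free catalyst + target (k = 3.80 /M/s)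
    partner + catalyst intermediate B → free catalyst + second product (k = 0.730 /M/s)
    starting material ⇌ dormant form (K = 0.380, k = 5.10 × 10⁻⁴ /s)

- Target is the largest pool at 56.7% in north-east, 57.8% in south-west and 59.2% in north. In north-east, 0.0194% of the charged partner, the limiting reagent, is still free at the end. The hold-back factor turns the 29.5% of free starting material in north into 59.3% target. A neighbour flask is north with 0.480 equiv of partner, and at its end starting material is the largest pool at 54.0%. The factor turns that into 25.5%, and that neighbour flask holds 25.4% target.

The data are calculated for substances that don't exist, noise included.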